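**Retrosynthetic overview**

1. Feature: in the 14-membered carbocycle C1–C14 (C1 = CH bearing isopropenyl, C3=C4 enoate, C6 ketone), the C13 ketone stands 1,4 to the C10 ketone of the oxolan-3-one ring (O bridging C8 and C11). A C13≡C14 alkyne is therefore a latent C13 ketone to which the C10 carbonyl can deliver oxygen.
2. Target 41 ⇐ cycloalkyne 40 by gold hydration at C13 (step 23) ⇐ open-chain diyne 39 by ring-closing alkyne metathesis at C13–C14 (step 22).
3. 39 ⇐ Still–Gennari Z-olefination at C3=C4 of aldehyde 14 (C14, C1–C3) with keto phosphonate 37 (C4–C13).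
4. 37 ⇐ oxolanone by Rh-carbenoid insertion into C8–H (C8 from (R)-pent-4-en-2-ol, C11 by glycolate alkylation), butynyl arm by decarboxylative alkynylation, allyl → bromoketone → phosphonate. 14 ⇐ deconjugative alkylation of a senecioyl imide (C1), then Corey–Fuchs methylalkyne.
5. Ring order: oxolan-3-one first (step 14), 14-membered carbocycle second (step 22).

Key step: step 22

Remark: the carbocycle numbering C1–C14 defined above is used throughout. The carbinol carbon of 33 and the phosphonate carbon of 37 are carried as epimer mixtures because both centres are destroyed later.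

**Fragment A (aldehyde 14)**

Step 1
Reactants: 1 (R)-4-benzyl-1,3-oxazolidin-2-one; 2 3-methylbut-2-enoyl chloride
Product: 4 (R)-4-benzyl-3-(3-methylbut-2-enoyl)-1,3-oxazolidin-2-one, via N-lithio oxazolidinone 3 (not isolated)
Conditions: n-BuLi, THF, −78 °C; then 2, −78 → 0 °C
Reagents that add atoms: n-butyllithium, [Li]CCCC (lithium of intermediate 3 only)
Why: N-acylation of the lithiated oxazolidinone by the acid chloride (imide formation); no stereocentre is formed.

Step 2
Reactants: 4 (R)-4-benzyl-3-(3-methylbut-2-enoyl)-1,3-oxazolidin-2-one; 5 tert-butyl bromoacetate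
Product: 7 tert-butyl (3R)-3-{[(4R)-4-benzyl-2-oxo-1,3-oxazolidin-3-yl]carbonyl}-4-methylpent-4-enoate, via sodium dienolate 6 (not isolated)
Conditions: NaN(SiMe3)2, THF, −78 °C; then 5, −78 → −40 °C
Reagents that add atoms: sodium bis(trimethylsilyl)amide, [Na+].C[Si](C)(C)[N-][Si](C)(C)C (sodium of intermediate 6 only)
Why: Auxiliary-controlled deconjugative alkylation (Evans alkylation of a dienolate): γ-deprotonation of the s-cis enoyl imide gives the chelated Z-dienolate, which is alkylated at the α-carbon on the face opposite the benzyl group, setting C1 and unveiling the isopropenyl group.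

Step 3
Reactants: 7 tert-butyl (3R)-3-{[(4R)-4-benzyl-2-oxo-1,3-oxazolidin-3-yl]carbonyl}-4-methylpent-4-enoate
Product: 8 tert-butyl (3R)-3-(hydroxymethyl)-4-methylpent-4-enoate
Conditions: LiBH4, MeOH (1 equiv), Et2O, 0 °C
Reagents that add atoms: none
Why: Reductive cleavage of the imide by LiBH4 is much faster than reduction of the tert-butyl ester, so the auxiliary is released and C14 reaches the alcohol level without touching C1.

Step 4
Reactants: 8 tert-butyl (3R)-3-(hydroxymethyl)-4-methylpent-4-enoate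
Product: 9 tert-butyl (3R)-3-formyl-4-methylpent-4-enoate
Conditions: Dess–Martin periodinane, NaHCO3, CH2Cl2, 0 °C → rt; used crude at once
Reagents that add atoms: none
Why: Dess–Martin oxidation under bicarbonate buffer is neither basic nor acidic, which should keep the α-stereocentre of the β,γ-unsaturated aldehyde from epimerising or moving into conjugation.

Step 5
Reactants: 9 tert-butyl (3R)-3-formyl-4-methylpent-4-enoate
Product: 10 tert-butyl (3S)-3-(2,2-dibromoethenyl)-4-methylpent-4-enoate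
Conditions: CBr4, PPh3, Zn dust, CH2Cl2, rt (ylide pre-formed); then 9, 0 °C → rt
Reagents that add atoms: carbon tetrabromide, BrC(Br)(Br)Br
Why: Ramirez dibromo-olefination (first half of the Corey–Fuchs sequence) with the pre-formed ylide is neutral, so the labile α-centre becomes a non-enolisable allylic carbon before any base is used.

Step 6
Reactants: 10 tert-butyl (3S)-3-(2,2-dibromoethenyl)-4-methylpent-4-enoate
Product: 11 (3S)-5,5-dibromo-3-(prop-1-en-2-yl)pent-4-en-1-ol
Conditions: i-Bu2AlH (2.5 equiv), CH2Cl2, −78 → 0 °C; potassium sodium tartrate work-up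
Reagents that add atoms: none
Why: Hydride reduction of the tert-butyl ester to the primary alcohol (C3) leaves the 1,1-dibromoalkene intact and removes the enolisable ester before the organolithium step.

Step 7
Reactants: 11 (3S)-5,5-dibromo-3-(prop-1-en-2-yl)pent-4-en-1-ol
Product: 13 (3R)-3-(prop-1-en-2-yl)hex-4-yn-1-ol, via dilithium alkoxide acetylide 12 (not isolated)
Conditions: n-BuLi (3.1 equiv), THF, −78 °C; then MeI, −78 °C → rt
Reagents that add atoms: iodomethane, CI; n-butyllithium, [Li]CCCC (lithium of intermediate 12 only)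
Why: Second half of the Corey–Fuchs sequence: after O-deprotonation, elimination to the bromoalkyne and bromine–lithium exchange give the lithium acetylide, whose C-methylation by MeI is far faster than O-methylation of the lithium alkoxide in THF.

Step 8
Reactants: 13 (3R)-3-(prop-1-en-2-yl)hex-4-yn-1-ol
Product: 14 (3R)-4-methyl-3-(prop-1-yn-1-yl)pent-4-enal
Conditions: Dess–Martin periodinane, NaHCO3, CH2Cl2, 0 °C; kept in solution (volatile)
Reagents that add atoms: none
Why: Dess–Martin oxidation gives the β-branched aldehyde under buffered conditions that leave the doubly activated C1–H of the skipped enyne untouched.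

**Fragment B (keto phosphonate 37)**

Step 9
Reactants: 15 (R)-pent-4-en-2-ol; 16 bromoacetic acid
Product: 18 2-{[(2R)-pent-4-en-2-yl]oxy}acetic acid, via sodium alkoxide 17 (not isolated)
Conditions: NaH (3 equiv), THF, 0 °C; then 16, 0 °C → reflux; HCl work-up
Reagents that add atoms: sodium hydride, [Na+].[H-] (sodium of intermediate 17 only)
Why: Williamson etherification of the secondary alkoxide with sodium bromoacetate; the C–O bond of the carbinol carbon (future C8) is not broken, so its R configuration is kept.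

Step 10
Reactants: 18 2-{[(2R)-pent-4-en-2-yl]oxy}acetic acid; 19 (S)-4-benzyl-1,3-oxazolidin-2-one
Product: 22 (4S)-4-benzyl-3-({[(2R)-pent-4-en-2-yl]oxy}acetyl)-1,3-oxazolidin-2-one, via mixed pivalic anhydride 20 (not isolated), via N-lithio oxazolidinone 21 (not isolated)
Conditions: t-BuCOCl, Et3N, THF, −78 → 0 °C; then 21 (from 19, n-BuLi, THF, −78 °C), −78 → 0 °C
Reagents that add atoms: pivaloyl chloride, CC(C)(C)C(Cl)=O (pivaloyl of intermediate 20 only); n-butyllithium, [Li]CCCC (lithium of intermediate 21 only)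
Why: Acylation of the lithiated oxazolidinone by the mixed anhydride, which is attacked at the less hindered glycolyl carbonyl.

Step 11
Reactants: 22 (4S)-4-benzyl-3-({[(2R)-pent-4-en-2-yl]oxy}acetyl)-1,3-oxazolidin-2-one; 5 tert-butyl bromoacetate
Product: 24 tert-butyl (3R)-4-[(4S)-4-benzyl-2-oxo-1,3-oxazolidin-3-yl]-4-oxo-3-{[(2R)-pent-4-en-2-yl]oxy}butanoate, via sodium enolate 23 (not isolated)
Conditions: NaN(SiMe3)2, THF, −78 °C; then 5, −78 → −45 °C
Reagents that add atoms: sodium bis(trimethylsilyl)amide, [Na+].C[Si](C)(C)[N-][Si](C)(C)C (sodium of intermediate 23 only)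
Why: Evans-type glycolate alkylation: the chelated Z-sodium enolate is alkylated by the α-bromo ester on the face opposite the benzyl group, which sets C11 (R).

Step 12
Reactants: 24 tert-butyl (3R)-4-[(4S)-4-benzyl-2-oxo-1,3-oxazolidin-3-yl]-4-oxo-3-{[(2R)-pent-4-en-2-yl]oxy}butanoate
Product: 26 (2R)-4-tert-butoxy-4-oxo-2-{[(2R)-pent-4-en-2-yl]oxy}butanoic acid, via lithium peroxycarboxylate 25 (not isolated)
Conditions: LiOH, H2O2, THF/H2O (3:1), 0 °C; then Na2SO3; HCl to pH 3
Reagents that add atoms: hydrogen peroxide, OO; lithium hydroxide, [Li+].[OH-] (lithium of intermediate 25 only)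
Why: Hydroperoxide-mediated exocyclic cleavage of the imide frees the α-alkoxy acid without epimerisation of C11 and leaves the tert-butyl ester.

Step 13
Reactants: 26 (2R)-4-tert-butoxy-4-oxo-2-{[(2R)-pent-4-en-2-yl]oxy}butanoic acid
Product: 28 tert-butyl (3R)-5-diazo-4-oxo-3-{[(2R)-pent-4-en-2-yl]oxy}pentanoate, via mixed isobutyl carbonic anhydride 27 (not isolated)
Conditions: i-BuOCOCl, Et3N, THF, −15 °C; then CH2N2, Et2O, −15 °C → rt
Reagents that add atoms: diazomethane, C=[N+]=[N-]; isobutyl chloroformate, CC(C)COC(Cl)=O (carbonate of intermediate 27 only)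
Why: Acylation of diazomethane by the mixed anhydride (first stage of an Arndt–Eistert sequence) gives the α-alkoxy diazoketone, in which the diazo carbon is the future C9, without touching C11.

Step 14
Reactants: 28 tert-butyl (3R)-5-diazo-4-oxo-3-{[(2R)-pent-4-en-2-yl]oxy}pentanoate
Product: 29 tert-butyl 2-[(2R,5R)-5-methyl-3-oxo-5-(prop-2-en-1-yl)oxolan-2-yl]acetate
Conditions: Rh2(OAc)4 (1 mol %), CH2Cl2, rt, slow addition of 28
Reagents that add atoms: none
Why: Rhodium-carbenoid 1,5 C–H insertion: the carbenoid carbon C9 inserts in a concerted way, with retention, into the ether-activated tertiary C8–H bond through a five-membered transition state, closing the oxolan-3-one and setting the quaternary C8 (R), while oxonium ylide formation would need a four-membered ring and the C12–H bonds are deactivated by the ester.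

Step 15
Reactants: 29 tert-butyl 2-[(2R,5R)-5-methyl-3-oxo-5-(prop-2-en-1-yl)oxolan-2-yl]acetate
Product: 30 2-[(2R,5R)-5-methyl-3-oxo-5-(prop-2-en-1-yl)oxolan-2-yl]acetic acid
Conditions: CF3CO2H, CH2Cl2, 0 °C → rt
Reagents that add atoms: none
Why: Acidolysis of the tert-butyl ester (loss of 2-methylpropene) frees the carboxylic acid on C12; ketone, ether and terminal alkene should survive brief exposure.

Step 16
Reactants: 30 2-[(2R,5R)-5-methyl-3-oxo-5-(prop-2-en-1-yl)oxolan-2-yl]acetic acid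
Product: 31 4,5,6,7-tetrachloro-1,3-dioxoisoindolin-2-yl 2-[(2R,5R)-5-methyl-3-oxo-5-(prop-2-en-1-yl)oxolan-2-yl]acetate
Conditions: N-hydroxytetrachlorophthalimide, N,N'-diisopropylcarbodiimide, DMAP (cat.), CH2Cl2, rt
Reagents that add atoms: N-hydroxytetrachlorophthalimide, ON1C(=O)c2c(Cl)c(Cl)c(Cl)c(Cl)c2C1=O
Why: Carbodiimide esterification gives the redox-active ester needed for decarboxylative coupling.

Step 17
Reactants: 31 4,5,6,7-tetrachloro-1,3-dioxoisoindolin-2-yl 2-[(2R,5R)-5-methyl-3-oxo-5-(prop-2-en-1-yl)oxolan-2-yl]acetate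
Product: 32 (2R,5R)-2-(but-2-yn-1-yl)-5-methyl-5-(prop-2-en-1-yl)oxolan-3-one
Conditions: prop-1-ynylzinc chloride (from prop-1-ynylmagnesium bromide, ZnCl2), NiCl2·6H2O (20 mol %), 4,4'-dimethoxy-2,2'-bipyridine (20 mol %), DMF/THF, rt
Reagents that add atoms: prop-1-ynylzinc chloride, CC#C[Zn]Cl
Why: Nickel-catalysed decarboxylative alkynylation (Negishi-type coupling of a redox-active ester): single-electron reduction releases CO2 and the primary C12 radical, which nickel captures and couples with the propynyl group from zinc; the organozinc does not add to the ketone and no stereocentre sits at the radical carbon.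

Step 18
Reactants: 32 (2R,5R)-2-(but-2-yn-1-yl)-5-methyl-5-(prop-2-en-1-yl)oxolan-3-one
Product: 33 (2R,5R)-5-(3-bromo-2-hydroxypropyl)-2-(but-2-yn-1-yl)-5-methyloxolan-3-one (both carbinol epimers)
Conditions: N-bromosuccinimide (1.05 equiv), THF/H2O (4:1), 0 °C
Reagents that add atoms: N-bromosuccinimide, O=C1CCC(=O)N1Br; water, O
Why: Bromohydrin formation: the terminal alkene takes up bromonium faster than the internal alkyne and water opens it at the more substituted carbon (Markovnikov), placing oxygen on C6 and bromine on C5; the new carbinol centre is formed unselectively and is removed in step 19.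

Step 19
Reactants: 33 (2R,5R)-5-(3-bromo-2-hydroxypropyl)-2-(but-2-yn-1-yl)-5-methyloxolan-3-one
Product: 34 (2R,5S)-5-(3-bromo-2-oxopropyl)-2-(but-2-yn-1-yl)-5-methyloxolan-3-one
Conditions: Dess–Martin periodinane, NaHCO3, CH2Cl2, rt
Reagents that add atoms: none
Why: Dess–Martin oxidation of the secondary bromohydrin gives the α-bromoketone (C6) under neutral conditions; the descriptor at C8 changes by priority only.

Step 20
Reactants: 34 (2R,5S)-5-(3-bromo-2-oxopropyl)-2-(but-2-yn-1-yl)-5-methyloxolan-3-one; 35 methyl bis(2,2,2-trifluoroethyl)phosphonoacetate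
Product: 37 methyl 2-[bis(2,2,2-trifluoroethoxy)phosphoryl]-5-[(2R,5R)-5-(but-2-yn-1-yl)-2-methyl-4-oxooxolan-2-yl]-4-oxopentanoate (both C2 epimers), via sodium phosphonoacetate 36 (not isolated)
Conditions: NaH, THF, 0 °C (35 in excess); then 34, 0 °C → rt
Reagents that add atoms: sodium hydride, [Na+].[H-] (sodium of intermediate 36 only)
Why: SN2 C-alkylation of the stabilised phosphonoacetate anion by the α-bromoketone forms the C4–C5 bond; an excess of the weakly basic nucleophile should suppress dialkylation and enolisation of the β-alkoxy ketone.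

**Union and end game**

Step 21
Reactants: 37 methyl 2-[bis(2,2,2-trifluoroethoxy)phosphoryl]-5-[(2R,5R)-5-(but-2-yn-1-yl)-2-methyl-4-oxooxolan-2-yl]-4-oxopentanoate; 14 (3R)-4-methyl-3-(prop-1-yn-1-yl)pent-4-enal
Product: 39 methyl (2Z,5R)-2-{3-[(2R,5R)-5-(but-2-yn-1-yl)-2-methyl-4-oxooxolan-2-yl]-2-oxopropyl}-6-methyl-5-(prop-1-yn-1-yl)hepta-2,6-dienoate, via potassium phosphonate carbanion 38 (not isolated)
Conditions: KN(SiMe3)2 (1.0 equiv), 18-crown-6, THF, −78 °C; then 14, −78 °C; NH4Cl quench at −78 °C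
Reagents that add atoms: potassium bis(trimethylsilyl)amide, [K+].C[Si](C)(C)[N-][Si](C)(C)C (potassium of intermediate 38 only)
Why: Still–Gennari olefination: the electron-poor trifluoroethyl phosphonate with a dissociated potassium counter-ion eliminates from the kinetically formed adduct faster than it equilibrates, giving the Z-enoate (ester cis to C2), and the aldehyde reacts in preference to both ketones.

Step 22
Reactants: 39 methyl (2Z,5R)-2-{3-[(2R,5R)-5-(but-2-yn-1-yl)-2-methyl-4-oxooxolan-2-yl]-2-oxopropyl}-6-methyl-5-(prop-1-yn-1-yl)hepta-2,6-dienoate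
Product: 40 methyl (1R,5Z,8R,12R)-1-methyl-3,13-dioxo-8-(prop-1-en-2-yl)-15-oxabicyclo[10.2.1]pentadec-5-en-9-yne-5-carboxylate (14-membered cycloalkyne, C13≡C14)
Conditions: [Mo(≡CC6H4-4-OMe)(OSiPh3)3] (15 mol %), powdered 5 Å molecular sieves, toluene, 2 mM, rt → 80 °C
Reagents that add atoms: none
Why: The molybdenum alkylidyne adds one methyl-capped alkyne of 39 in a [2+2] step to a molybdenacyclobutadiene whose cycloreversion loads the substrate onto the metal, and a second [2+2]/retro-[2+2] sequence with the other alkyne forms the C13≡C14 bond and expels but-2-yne. The closest known reaction type is ring-closing alkyne metathesis of methyl-capped diynes to 12- to 20-membered cycloalkynes with silanolate molybdenum alkylidynes. The one ring closed is the 14-membered carbocycle, by end-to-end macrocyclisation, with the linear C12–C13≡C14–C1 unit lying in the ten-atom bridge that spans the trans-disposed C8 and C11 of the oxolanone. No stereocentre is formed; C1, C8 and C11 are not involved, and the Z-enoate is not at risk because alkenes do not enter the metallacyclobutadiene manifold. The step needs alkyne-over-alkene chemoselectivity (inherent to the alkylidyne, which ignores the isopropenyl and enoate double bonds), tolerance of two ketones, an ester and an ether (the silanolate ligands temper the Lewis acidity of molybdenum), and ring-over-oligomer selectivity (high dilution, with the sieves trapping but-2-yne so that closure is not reversed).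

Step 23
Reactants: 40 methyl (1R,5Z,8R,12R)-1-methyl-3,13-dioxo-8-(prop-1-en-2-yl)-15-oxabicyclo[10.2.1]pentadec-5-en-9-yne-5-carboxylate
Product: 41 methyl (1R,5Z,8S,12R)-1-methyl-3,10,13-trioxo-8-(prop-1-en-2-yl)-15-oxabicyclo[10.2.1]pentadec-5-ene-5-carboxylate (CNP0163183.3)
Conditions: (Ph3P)AuNTf2 (5 mol %), 1,4-dioxane/H2O (10:1), rt
Reagents that add atoms: water, O
Why: Gold-catalysed carbonyl-assisted alkyne hydration: π-activation of C13≡C14 triggers 5-exo-dig attack of the C10 carbonyl oxygen on C13, water opens the cyclic oxocarbenium ion and protodeauration leaves the ketone at C13 only, while the electron-poor enoate and the isopropenyl group are poor nucleophiles toward the activated alkyne (the descriptor at C1 changes from R to S by priority only).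

**Compound list**

1 | (R)-4-benzyl-1,3-oxazolidin-2-one | O=C1N[C@H](Cc2ccccc2)CO1 | starting material
2 | 3-methylbut-2-enoyl chloride | CC(C)=CC(Cl)=O | starting material
3 | lithium (R)-4-benzyl-2-oxo-1,3-oxazolidin-3-ide | [Li+].O=C1[N-][C@H](Cc2ccccc2)CO1 | intermediate (not isolated)
4 | (R)-4-benzyl-3-(3-methylbut-2-enoyl)-1,3-oxazolidin-2-one | CC(C)=CC(=O)N1[C@H](Cc2ccccc2)COC1=O | intermediate
5 | tert-butyl bromoacetate | CC(C)(C)OC(=O)CBr | starting material
6 | sodium (Z)-1-[(4R)-4-benzyl-2-oxo-1,3-oxazolidin-3-yl]-3-methylbuta-1,3-dien-1-olate | [Na+].C=C(C)/C=C(\[O-])N1[C@H](Cc2ccccc2)COC1=O | intermediate (not isolated)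
7 | tert-butyl (3R)-3-{[(4R)-4-benzyl-2-oxo-1,3-oxazolidin-3-yl]carbonyl}-4-methylpent-4-enoate | C=C(C)[C@@H](CC(=O)OC(C)(C)C)C(=O)N1[C@H](Cc2ccccc2)COC1=O | intermediate
8 | tert-butyl (3R)-3-(hydroxymethyl)-4-methylpent-4-enoate | C=C(C)[C@@H](CC(=O)OC(C)(C)C)CO | intermediate
9 | tert-butyl (3R)-3-formyl-4-methylpent-4-enoate | C=C(C)[C@@H](CC(=O)OC(C)(C)C)C=O | intermediate
10 | tert-butyl (3S)-3-(2,2-dibromoethenyl)-4-methylpent-4-enoate | C=C(C)[C@@H](CC(=O)OC(C)(C)C)C=C(Br)Br | intermediate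
11 | (3S)-5,5-dibromo-3-(prop-1-en-2-yl)pent-4-en-1-ol | C=C(C)[C@@H](CCO)C=C(Br)Br | intermediate
12 | dilithium alkoxide acetylide of (3R)-3-(prop-1-en-2-yl)pent-4-yn-1-ol | [Li+].[Li+].C=C(C)[C@@H](CC[O-])C#[C-] | intermediate (not isolated)
13 | (3R)-3-(prop-1-en-2-yl)hex-4-yn-1-ol | C=C(C)[C@@H](CCO)C#CC | intermediate
14 | (3R)-4-methyl-3-(prop-1-yn-1-yl)pent-4-enal | CC#C[C@@H](C(C)=C)CC=O | intermediate
15 | (R)-pent-4-en-2-ol | C[C@@H](O)CC=C | starting material
16 | bromoacetic acid | OC(=O)CBr | starting material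
17 | sodium (R)-pent-4-en-2-olate | [Na+].C[C@@H]([O-])CC=C | intermediate (not isolated)
18 | 2-{[(2R)-pent-4-en-2-yl]oxy}acetic acid | C[C@@H](OCC(=O)O)CC=C | intermediate
19 | (S)-4-benzyl-1,3-oxazolidin-2-one | O=C1N[C@@H](Cc2ccccc2)CO1 | starting material
20 | 2-{[(2R)-pent-4-en-2-yl]oxy}acetic pivalic anhydride | C[C@@H](OCC(=O)OC(=O)C(C)(C)C)CC=C | intermediate (not isolated)
21 | lithium (S)-4-benzyl-2-oxo-1,3-oxazolidin-3-ide | [Li+].O=C1[N-][C@@H](Cc2ccccc2)CO1 | intermediate (not isolated)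
22 | (4S)-4-benzyl-3-({[(2R)-pent-4-en-2-yl]oxy}acetyl)-1,3-oxazolidin-2-one | C[C@@H](OCC(=O)N1[C@@H](Cc2ccccc2)COC1=O)CC=C | intermediate
23 | sodium (Z)-enolate of 22 | [Na+].C[C@@H](O/C=C(\[O-])N1[C@@H](Cc2ccccc2)COC1=O)CC=C | intermediate (not isolated)
24 | tert-butyl (3R)-4-[(4S)-4-benzyl-2-oxo-1,3-oxazolidin-3-yl]-4-oxo-3-{[(2R)-pent-4-en-2-yl]oxy}butanoate | C[C@@H](O[C@H](CC(=O)OC(C)(C)C)C(=O)N1[C@@H](Cc2ccccc2)COC1=O)CC=C | intermediate
25 | lithium (2R)-4-tert-butoxy-4-oxo-2-{[(2R)-pent-4-en-2-yl]oxy}butaneperoxoate | [Li+].C[C@@H](O[C@H](CC(=O)OC(C)(C)C)C(=O)O[O-])CC=C | intermediate (not isolated)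
26 | (2R)-4-tert-butoxy-4-oxo-2-{[(2R)-pent-4-en-2-yl]oxy}butanoic acid | C[C@@H](O[C@H](CC(=O)OC(C)(C)C)C(=O)O)CC=C | intermediate
27 | mixed isobutyl carbonic anhydride of 26 | C[C@@H](O[C@H](CC(=O)OC(C)(C)C)C(=O)OC(=O)OCC(C)C)CC=C | intermediate (not isolated)
28 | tert-butyl (3R)-5-diazo-4-oxo-3-{[(2R)-pent-4-en-2-yl]oxy}pentanoate | C[C@@H](O[C@H](CC(=O)OC(C)(C)C)C(=O)C=[N+]=[N-])CC=C | intermediate
29 | tert-butyl 2-[(2R,5R)-5-methyl-3-oxo-5-(prop-2-en-1-yl)oxolan-2-yl]acetate | C=CC[C@]1(C)CC(=O)[C@@H](CC(=O)OC(C)(C)C)O1 | intermediate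
30 | 2-[(2R,5R)-5-methyl-3-oxo-5-(prop-2-en-1-yl)oxolan-2-yl]acetic acid | C=CC[C@]1(C)CC(=O)[C@@H](CC(=O)O)O1 | intermediate
31 | 4,5,6,7-tetrachloro-1,3-dioxoisoindolin-2-yl 2-[(2R,5R)-5-methyl-3-oxo-5-(prop-2-en-1-yl)oxolan-2-yl]acetate | C=CC[C@]1(C)CC(=O)[C@@H](CC(=O)ON2C(=O)c3c(Cl)c(Cl)c(Cl)c(Cl)c3C2=O)O1 | intermediate
32 | (2R,5R)-2-(but-2-yn-1-yl)-5-methyl-5-(prop-2-en-1-yl)oxolan-3-one | C=CC[C@]1(C)CC(=O)[C@@H](CC#CC)O1 | intermediate
33 | (2R,5R)-5-(3-bromo-2-hydroxypropyl)-2-(but-2-yn-1-yl)-5-methyloxolan-3-one | OC(CBr)C[C@]1(C)CC(=O)[C@@H](CC#CC)O1 | intermediate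
34 | (2R,5S)-5-(3-bromo-2-oxopropyl)-2-(but-2-yn-1-yl)-5-methyloxolan-3-one | BrCC(=O)C[C@]1(C)CC(=O)[C@@H](CC#CC)O1 | intermediate
35 | methyl bis(2,2,2-trifluoroethyl)phosphonoacetate | COC(=O)CP(=O)(OCC(F)(F)F)OCC(F)(F)F | starting material
36 | sodium salt of 35 (phosphonoacetate carbanion) | [Na+].COC(=O)[CH-]P(=O)(OCC(F)(F)F)OCC(F)(F)F | intermediate (not isolated)
37 | methyl 2-[bis(2,2,2-trifluoroethoxy)phosphoryl]-5-[(2R,5R)-5-(but-2-yn-1-yl)-2-methyl-4-oxooxolan-2-yl]-4-oxopentanoate | COC(=O)C(CC(=O)C[C@]1(C)CC(=O)[C@@H](CC#CC)O1)P(=O)(OCC(F)(F)F)OCC(F)(F)F | intermediate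
38 | potassium salt of 37 (phosphonate carbanion) | [K+].COC(=O)[C-](CC(=O)C[C@]1(C)CC(=O)[C@@H](CC#CC)O1)P(=O)(OCC(F)(F)F)OCC(F)(F)F | intermediate (not isolated)
39 | methyl (2Z,5R)-2-{3-[(2R,5R)-5-(but-2-yn-1-yl)-2-methyl-4-oxooxolan-2-yl]-2-oxopropyl}-6-methyl-5-(prop-1-yn-1-yl)hepta-2,6-dienoate | CC#C[C@@H](C(C)=C)C/C=C(\C(=O)OC)CC(=O)C[C@]1(C)CC(=O)[C@@H](CC#CC)O1 | intermediate
40 | methyl (1R,5Z,8R,12R)-1-methyl-3,13-dioxo-8-(prop-1-en-2-yl)-15-oxabicyclo[10.2.1]pentadec-5-en-9-yne-5-carboxylate | C=C(C)[C@H]1C/C=C(\C(=O)OC)CC(=O)C[C@]2(C)CC(=O)[C@@H](CC#C1)O2 | intermediate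
41 | methyl (1R,5Z,8S,12R)-1-methyl-3,10,13-trioxo-8-(prop-1-en-2-yl)-15-oxabicyclo[10.2.1]pentadec-5-ene-5-carboxylate | C=C(C)[C@H]1C/C=C(\C(=O)OC)CC(=O)C[C@]2(C)CC(=O)[C@@H](CC(=O)C1)O2 | target

**Step count and risks**

Total step count: 23 (fragment A 8, fragment B 12, union and end game 3).
Longest linear sequence: 15 steps (steps 9–23, from (R)-pent-4-en-2-ol).

Steps most likely to fail:

Step 22 (ring-closing alkyne metathesis). Intermolecular metathesis to cyclic dimers and oligomers may outrun closure of the trans-bridged ring at any practical dilution. The fallback sets out from 37 and 13 and comes back at 40. It forms the C13≡C14 bond between two molecules and closes the ring at C3=C4 instead. Alcohol 13 is silylated (t-BuMe2SiCl, imidazole, CH2Cl2) to tert-butyldimethyl{[(3R)-3-(prop-1-en-2-yl)hex-4-yn-1-yl]oxy}silane F1. Alkyne cross-metathesis of 37 with an excess of F1 (same molybdenum alkylidyne and sieves, toluene, 0.1 M) should give methyl 2-[bis(2,2,2-trifluoroethoxy)phosphoryl]-5-[(2R,5R)-5-{(4R)-6-[(tert-butyldimethylsilyl)oxy]-4-(prop-1-en-2-yl)hex-2-yn-1-yl}-2-methyl-4-oxooxolan-2-yl]-4-oxopentanoate F2. HF·pyridine in THF should free the primary alcohol, the 6-hydroxy analogue of F2, F3. Dess–Martin oxidation should give the aldehyde, the 6-oxo analogue of F2, F4. An intramolecular Still–Gennari olefination (KN(SiMe3)2, 18-crown-6, THF, 1 mM, −78 °C) should then close the 14-membered ring to 40.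

Step 14 (rhodium-carbenoid C–H insertion). The carbenoid may add to the terminal alkene (cyclopropanation through a seven-membered ring) instead of inserting into the C8–H bond. The fallback sets out from 26 and comes back at 29. It takes the alkene out of reach for the carbenoid step. Br2 (CH2Cl2, −78 °C) should convert 26 into (2R)-4-tert-butoxy-2-{[(2R)-4,5-dibromopentan-2-yl]oxy}-4-oxobutanoic acid F5. Activation as in step 13 gives the mixed isobutyl carbonic anhydride of F5, F6, and CH2N2 then gives tert-butyl (3R)-5-diazo-3-{[(2R)-4,5-dibromopentan-2-yl]oxy}-4-oxopentanoate F7. Rh2(OAc)4 should now give tert-butyl 2-[(2R,5S)-5-(2,3-dibromopropyl)-5-methyl-3-oxooxolan-2-yl]acetate F8. Zn dust (THF/AcOH, 0 °C) regenerates the alkene and returns 29.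

Step 17 (decarboxylative alkynylation). The redox-active ester may be consumed by acyl substitution or hydrolysis, or the C12 radical may be reduced before nickel captures it. The fallback sets out from 29 and comes back at 32. It is a polar homologation with the ketone masked. Ketalisation (1,2-bis(trimethylsilyloxy)ethane, Me3SiOTf cat., CH2Cl2, −78 °C) should give tert-butyl 2-[(6R,8R)-8-methyl-8-(prop-2-en-1-yl)-1,4,7-trioxaspiro[4.4]nonan-6-yl]acetate F9. LiAlH4 (THF, 0 °C) should give 2-[(6R,8R)-8-methyl-8-(prop-2-en-1-yl)-1,4,7-trioxaspiro[4.4]nonan-6-yl]ethan-1-ol F10. Dess–Martin oxidation should give 2-[(6R,8R)-8-methyl-8-(prop-2-en-1-yl)-1,4,7-trioxaspiro[4.4]nonan-6-yl]acetaldehyde F11. CBr4/PPh3/Zn should give (6R,8R)-6-(3,3-dibromoprop-2-en-1-yl)-8-methyl-8-(prop-2-en-1-yl)-1,4,7-trioxaspiro[4.4]nonane F12. n-BuLi followed by MeI should give (6R,8R)-6-(but-2-yn-1-yl)-8-methyl-8-(prop-2-en-1-yl)-1,4,7-trioxaspiro[4.4]nonane F13. Aqueous HCl in THF then returns ketone 32.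

**Further compounds**

F1 | step 22 | tert-butyldimethyl{[(3R)-3-(prop-1-en-2-yl)hex-4-yn-1-yl]oxy}silane | CC#C[C@@H](C(C)=C)CCO[Si](C)(C)C(C)(C)C
F2 | step 22 | methyl 2-[bis(2,2,2-trifluoroethoxy)phosphoryl]-5-[(2R,5R)-5-{(4R)-6-[(tert-butyldimethylsilyl)oxy]-4-(prop-1-en-2-yl)hex-2-yn-1-yl}-2-methyl-4-oxooxolan-2-yl]-4-oxopentanoate | COC(=O)C(CC(=O)C[C@]1(C)CC(=O)[C@@H](CC#C[C@@H](C(C)=C)CCO[Si](C)(C)C(C)(C)C)O1)P(=O)(OCC(F)(F)F)OCC(F)(F)F
F3 | step 22 | methyl 2-[bis(2,2,2-trifluoroethoxy)phosphoryl]-5-[(2R,5R)-5-{(4R)-6-hydroxy-4-(prop-1-en-2-yl)hex-2-yn-1-yl}-2-methyl-4-oxooxolan-2-yl]-4-oxopentanoate | COC(=O)C(CC(=O)C[C@]1(C)CC(=O)[C@@H](CC#C[C@@H](C(C)=C)CCO)O1)P(=O)(OCC(F)(F)F)OCC(F)(F)F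
F4 | step 22 | methyl 2-[bis(2,2,2-trifluoroethoxy)phosphoryl]-5-[(2R,5R)-2-methyl-4-oxo-5-{(4R)-6-oxo-4-(prop-1-en-2-yl)hex-2-yn-1-yl}oxolan-2-yl]-4-oxopentanoate | COC(=O)C(CC(=O)C[C@]1(C)CC(=O)[C@@H](CC#C[C@@H](C(C)=C)CC=O)O1)P(=O)(OCC(F)(F)F)OCC(F)(F)F
F5 | step 14 | (2R)-4-tert-butoxy-2-{[(2R)-4,5-dibromopentan-2-yl]oxy}-4-oxobutanoic acid | C[C@@H](O[C@H](CC(=O)OC(C)(C)C)C(=O)O)CC(Br)CBr
F6 | step 14 | mixed isobutyl carbonic anhydride of F5 | C[C@@H](O[C@H](CC(=O)OC(C)(C)C)C(=O)OC(=O)OCC(C)C)CC(Br)CBr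
F7 | step 14 | tert-butyl (3R)-5-diazo-3-{[(2R)-4,5-dibromopentan-2-yl]oxy}-4-oxopentanoate | C[C@@H](O[C@H](CC(=O)OC(C)(C)C)C(=O)C=[N+]=[N-])CC(Br)CBr
F8 | step 14 | tert-butyl 2-[(2R,5S)-5-(2,3-dibromopropyl)-5-methyl-3-oxooxolan-2-yl]acetate | BrCC(Br)C[C@]1(C)CC(=O)[C@@H](CC(=O)OC(C)(C)C)O1
F9 | step 17 | tert-butyl 2-[(6R,8R)-8-methyl-8-(prop-2-en-1-yl)-1,4,7-trioxaspiro[4.4]nonan-6-yl]acetate | C=CC[C@]1(C)CC2(OCCO2)[C@@H](CC(=O)OC(C)(C)C)O1
F10 | step 17 | 2-[(6R,8R)-8-methyl-8-(prop-2-en-1-yl)-1,4,7-trioxaspiro[4.4]nonan-6-yl]ethan-1-ol | C=CC[C@]1(C)CC2(OCCO2)[C@@H](CCO)O1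
F11 | step 17 | 2-[(6R,8R)-8-methyl-8-(prop-2-en-1-yl)-1,4,7-trioxaspiro[4.4]nonan-6-yl]acetaldehyde | C=CC[C@]1(C)CC2(OCCO2)[C@@H](CC=O)O1
F12 | step 17 | (6R,8R)-6-(3,3-dibromoprop-2-en-1-yl)-8-methyl-8-(prop-2-en-1-yl)-1,4,7-trioxaspiro[4.4]nonane | C=CC[C@]1(C)CC2(OCCO2)[C@@H](CC=C(Br)Br)O1
F13 | step 17 | (6R,8R)-6-(but-2-yn-1-yl)-8-methyl-8-(prop-2-en-1-yl)-1,4,7-trioxaspiro[4.4]nonane | C=CC[C@]1(C)CC2(OCCO2)[C@@H](CC#CC)O1
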